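Late in the cedar run I saw nothing move: from 5.00 min to 25.0 min the substrate reading stayed between 38.6% and 39.2%, with that much of the charge unused.

| flask | substrate | reagent | initiator | temperature | remark | time |
|---|---|---|---|---|---|---|
| cedar | 0.12 M | 0.132 M | 0.90 mM | 110 °C | the very flask that is asked about, followed so far |  |
| larch | 0.12 M | 0.132 M | 1.8 mM | 116 °C | run made earlier |  |
| flask | 0.12 M | 0.132 M | 0.90 mM | 110 °C |  | 25 min |

- cedar (time / min: product / %, substrate / %): 1.50: 57.1, 42.3; 5.00: 60.7, 39.0; 8.00: 61.0, 39.2; 15.0: 61.0, 38.7; 20.0: 60.7, 39.2; 25.0: 61.9, 38.6
- larch (time / s: product / %, substrate / %): 10.0: 33.9, 65.8; 20.0: 49.0, 51.2; 40.0: 61.5, 39.3; 60.0: 65.5, 35.4; 80.0: 66.4, 33.9; 120: 67.4, 33.2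

(each reading ± 0.3 percentage points)

- north-west: at 25 min add reagent, 50.0% of the amount charged, then wait 12 min
- south-east: at 25 min add substrate, 50.0% of the amount charged, then wait 12 min
- west: at 25 min raise the temperature by 10 K, then wait 12 min
- south-west: change nothing and wait 12 min more

- for product the crystals are counted in
- as a solid, counted per litre of solution: crystals
- the volume of additions can be left aside
- the analysis behind the earlier runs scatters by 0.3 percentage points, standard deviation
- steps thought possible: 2 reagent -> homo dimer; substrate + initiating radical -> chain carrier; initiator -> 2 initiating radical; reagent + chain carrier -> product + initiating radical; crystals <-> product; 2 initiating radical -> ended chains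

- product, in percent of the substrate first charged, at 25 min
- which option adds most product ("none" when 2 percentage points or less is all one gets) (north-west / south-east / west / south-west / none)
- product present, in percent of the substrate first charged, after south-east
- product present, in percent of the substrate first charged, after south-west

I reckoned from the fastest rung upward. At 1.50 min product and substrate already summed to 99.4% of the charge, against a scatter of 0.3 percentage points per reading, so I treated the chain carrier as a passing form. I took substrate to fall pseudo-first-order in the initiating radical, and I took that radical's level to follow the root of the initiator, made singly and lost in pairs.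

The cedar plateau gives 0.943 for the reach, the logarithm of charged over final substrate fraction. At fixed temperature I expected it to go as the root of the initiator charge. Larch, with twice the initiator, reached 1.10 against the root's 1.33, but its temperature differed, so it could not test this.

Next rung: at 1.50 min cedar had 8.78% of its reach unspent. Taken as a first-order decay, that gives the unspent reach a half-life of 0.427 min, which reads as an initiator half-life of 0.213 min. Last rung: 25 min is 58.5 such half-lives of the reach. So I expected product at 61.1% and no option worth 2 points.

The forecast gave 61.1% (60.7% to 61.5%), 61.1% after south-east, 61.1% after south-west and best none: “Adding reagent or substrate, heating, or waiting all give essentially nothing.”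

The flask gave 61.3%, 61.3% after south-east, 61.3% after south-west and best none; north-west added 0.047 points, more than any other option and less than 2 points. At 2.50 min it held 0.0322% of its initiator; the root, 1.79%, taken as the unspent share of the reach, puts substrate at 39.6%, and 39.6% stood there.

    2 reagent → homo dimer (k = 0.0876 M⁻¹ s⁻¹, Ea = 87.0 kJ mol⁻¹)
    substrate + initiating radical → chain carrier (k = 13100 M⁻¹ s⁻¹, Ea = 27.0 kJ mol⁻¹)
    initiator → 2 initiating radical (k = 0.0536 s⁻¹, Ea = 115 kJ mol⁻¹)
    reagent + chain carrier → product + initiating radical (k = 31200 M⁻¹ s⁻¹, Ea = 38.0 kJ mol⁻¹)
    crystals ⇌ product, rate k5*(cs5 - [product]) while solid is left; crystals form when [product] > cs5 (solubility = 4.50 mM, k = 1.12 s⁻¹)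
    2 initiating radical → ended chains (k = 1.30 × 10⁷ M⁻¹ s⁻¹, Ea = 15.0 kJ mol⁻¹)
    (constants at 110 °C)

The neighbour took 60.0% of this flask's initiator at the same temperature. The root cuts the reach to 0.731, which gives product 51.9%. Computed, that neighbour gave 52.1%.

(The data are calculated from invented constants.)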